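**Retrosynthetic overview**

1. The 1,2-dioxene ring (C–O–O–C–C=C) is grown from the five-membered C4S ring of 2,4-dimethylthiophene 1,1-dioxide 15: the same four carbons are kept, the one-atom SO2 bridge is expelled and the two-atom O–O bridge is taken up in the same flask (5 → 6 ring atoms).
2. The cyclohexene ring comes from [4+2] addition of 15 across the strained C2=C3 bond of cyclobutene 13, so 18 ⇒ 13 + 15 + O2.
3. 13 ⇒ γ-pyranone annulation (triketide route) onto cyclobutene acid 6; 6 ⇒ Pd-catalysed asymmetric allylic methylation of the photo-lactone 5 of 3,5-dimethyl-2-pyranone 4.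
4. Ring order: cyclobutene (4π photoclosure) → γ-pyranone → cyclohexadiene ([4+2]/–SO2) → 1,2-dioxene.
5. Enabling feature: the strained, trisubstituted C2=C3 π-bond of the cyclobutene ring in 13, flanked by the C1 and C4 stereocenters, together with the cheletropically labile SO2 of the C4S ring.

Key step: step 9

Assumption: 1, 2, 7, 8, 14 and 4,6-dimethyl-2H-pyran-2-one are purchased; the enantiomer of the phosphoramidite ligand in step 4 is chosen by experiment to give (1R,4R)-6; CIP descriptors were derived from the SMILES strings, which are authoritative.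

**Route**

Step 1
Reactants: 1 (E)-3-ethoxy-2-methylprop-2-enal; 2 triethyl 2-phosphonopropionate
Product: 3 ethyl (2E,4E)-5-ethoxy-2,4-dimethylpenta-2,4-dienoate
Conditions: NaH, THF, 0 °C → rt
Reagents that add atoms: none
Why: Horner–Wadsworth–Emmons olefination of the vinylogous formate aldehyde; the 2E/2Z ratio does not matter because step 2 equilibrates this double bond.

Step 2
Reactants: 3 ethyl (2E,4E)-5-ethoxy-2,4-dimethylpenta-2,4-dienoate
Product: 4 3,5-dimethyl-2H-pyran-2-one
Conditions: 6 M HCl/AcOH, 90 °C
Reagents that add atoms: water, O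
Why: Acid hydrolysis of the enol ether followed by enol-lactonization (2-pyranone synthesis from a 5-oxo-2-enoate); the push–pull diene should isomerize E/Z through its C2-protonated oxocarbenium ion, and only the Z form can close, so the material should funnel to the pyranone.

Step 3
Reactants: 4 3,5-dimethyl-2H-pyran-2-one
Product: 5 rac-4,6-dimethyl-2-oxabicyclo[2.2.0]hex-5-en-3-one (cis-fused photo-pyrone lactone)
Conditions: hν (300 nm), Et2O, –10 °C, flow; used as a solution
Reagents that add atoms: none
Why: Photochemical disrotatory 4π-electrocyclization of the pyranone diene (C3–C6 bond) to the bicyclic β-lactone, which is necessarily cis-fused and racemic.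

Step 4
Reactants: 5 rac-4,6-dimethyl-2-oxabicyclo[2.2.0]hex-5-en-3-one
Product: 6 (1R,4R)-1,3,4-trimethylcyclobut-2-ene-1-carboxylic acid (CO2H and 4-Me trans)
Conditions: Pd2(dba)3 (2.5 mol %), BINOL-derived chiral phosphoramidite (6 mol %), Me2Zn, THF, –20 → 0 °C; then 1 M HCl
Reagents that add atoms: dimethylzinc, C[Zn]C
Why: Deracemizing Pd-catalysed asymmetric allylic alkylation: Pd(0) ionizes the strained allylic lactone with inversion to a Cs-symmetric η3-cyclobutenyl carboxylate common to both enantiomers of 5, and inner-sphere methyl transfer to one enantiotopic allyl terminus, selected by the ligand, should place the new methyl anti to the carboxylate (cis to the C1 methyl) and so fix both stereocenters.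

Step 5
Reactants: 6 (1R,4R)-1,3,4-trimethylcyclobut-2-ene-1-carboxylic acid; 7 1,1'-carbonyldiimidazole; 8 ethyl 2-methyl-3-oxopentanoate
Product: 11 ethyl 2,4-dimethyl-3,5-dioxo-5-[(1R,4R)-1,3,4-trimethylcyclobut-2-en-1-yl]pentanoate (epimer/enol mixture), via acyl imidazolide 9 (not isolated), via dilithium dienolate 10 (not isolated)
Conditions: 6 + 7, THF, rt → 40 °C; 8 + LDA (2.1 equiv), THF, –78 → 0 °C; combine at –78 → 0 °C; then 1 M HCl
Reagents that add atoms: none
Why: Claisen-type C-acylation at the terminal carbon of the β-keto ester dianion by the acyl imidazolide; C1 of the cyclobutene is quaternary, so no stereocenter can epimerize.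

Step 6
Reactants: 11 ethyl 2,4-dimethyl-3,5-dioxo-5-[(1R,4R)-1,3,4-trimethylcyclobut-2-en-1-yl]pentanoate
Product: 12 4-hydroxy-3,5-dimethyl-6-[(1R,4R)-1,3,4-trimethylcyclobut-2-en-1-yl]-2H-pyran-2-one
Conditions: DBU, toluene, 60 °C
Reagents that add atoms: none
Why: Base-mediated enol-lactonization of the β,δ-diketo ester (triketide cyclization) to the 4-hydroxy-2-pyranone; the two epimerizable chain carbons become sp2.

Step 7
Reactants: 12 4-hydroxy-3,5-dimethyl-6-[(1R,4R)-1,3,4-trimethylcyclobut-2-en-1-yl]-2H-pyran-2-one
Product: 13 2-methoxy-3,5-dimethyl-6-[(1R,4R)-1,3,4-trimethylcyclobut-2-en-1-yl]-4H-pyran-4-one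
Conditions: MeOSO2F, CH2Cl2, 0 °C → rt; aq. NaHCO3
Reagents that add atoms: methyl fluorosulfonate, COS(=O)(=O)F
Why: Hard O-methylation at the 2-pyranone carbonyl oxygen and loss of the 4-OH proton should give the α-methoxy-γ-pyranone regioisomer (regioselective pyranone methylation).

Step 8
Reactants: 14 2,4-dimethylthiophene
Product: 15 2,4-dimethylthiophene 1,1-dioxide
Conditions: dimethyldioxirane (2.2 equiv), acetone, –20 °C; used fresh
Reagents that add atoms: dimethyldioxirane, CC1(C)OO1
Why: Electrophilic S-oxidation of the thiophene under neutral, cold conditions, which should deliver the non-aromatic dioxide before it can dimerize.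

Step 9
Reactants: 13 2-methoxy-3,5-dimethyl-6-[(1R,4R)-1,3,4-trimethylcyclobut-2-en-1-yl]-4H-pyran-4-one; 15 2,4-dimethylthiophene 1,1-dioxide
Product: 18 2-methoxy-3,5-dimethyl-6-[(1S,2R,3S,4R,5R,6R)-1,3,4,5,10-pentamethyl-7,8-dioxatricyclo[4.2.2.0^2,5]dec-9-en-3-yl]-4H-pyran-4-one, via bridged sulfone 16 (not isolated), via diene 17 (not isolated)
Conditions: 15 (3 equiv, slow addition), CH2Cl2, 30 °C, dark, Ar; then TPP (1 mol %), O2, white LEDs, –30 °C
Reagents that add atoms: dioxygen, O=O
Why: The electron-poor diene 15 should add with inverse electron demand across the strained C2=C3 bond of 13 (its C5–H terminus to the methylated alkene carbon, its C2–Me terminus to the CH carbon, so that no bond forms between two methyl-bearing carbons); the 7-thiabicyclo[2.2.1]hept-2-ene 7,7-dioxide 16 is expected to lose SO2 cheletropically below room temperature, and the s-cis diene 17 then takes up 1O2 in a second [4+2]; the closest precedents are the Diels–Alder/SO2-extrusion of thiophene 1,1-dioxides with strained cycloalkenes and the photooxygenation of bicyclo[4.2.0]octa-2,4-dienes. The cyclohexadiene ring closes by an intermolecular suprafacial [4+2]; the 1,2-dioxene ring is the five-membered C4S ring of 15/16 enlarged by one atom, its four carbons being kept while the SO2 bridge is exchanged for the O–O bridge (cheletropic extrusion, then suprafacial [4+2] of 1O2). The two ring-fusion carbons are set cis by the suprafacial addition, on the face of 13 that carries the pyranone at C1 and H at C4, i.e. anti to both ring methyls fixed in step 4; the two peroxide carbons are then set by approach of 1O2 to the convex face of 17, anti to the cyclobutane. The step needs regio- and π-facial selectivity in the first cycloaddition, which rest on the 1,3-dimethyl pattern of 15 against the trisubstituted alkene and on the two cis methyls of 13, and it needs chemoselectivity of 1O2 for the diene, secured by admitting O2 and light only after 13 is consumed. Keeping everything at or below 30 °C should avoid the retro-6π/8π valence tautomerism of 17 that would scramble the ring fusion and erode the ee.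

**Compound list**

1 | (E)-3-ethoxy-2-methylprop-2-enal | CCO/C=C(\C)C=O | starting material
2 | triethyl 2-phosphonopropionate | CCOC(=O)C(C)P(=O)(OCC)OCC | starting material
3 | ethyl (2E,4E)-5-ethoxy-2,4-dimethylpenta-2,4-dienoate | CCO/C=C(\C)/C=C(\C)C(=O)OCC | intermediate
4 | 3,5-dimethyl-2H-pyran-2-one | CC1=CC(C)=COC1=O | intermediate
5 | rac-4,6-dimethyl-2-oxabicyclo[2.2.0]hex-5-en-3-one (cis-fused; one enantiomer drawn) | O=C1O[C@@H]2C(C)=C[C@]12C | intermediate
6 | (1R,4R)-1,3,4-trimethylcyclobut-2-ene-1-carboxylic acid | OC(=O)[C@@]1(C)[C@H](C)C(C)=C1 | intermediate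
7 | 1,1'-carbonyldiimidazole | O=C(n1ccnc1)n1ccnc1 | starting material
8 | ethyl 2-methyl-3-oxopentanoate | CCC(=O)C(C)C(=O)OCC | starting material
9 | 1-[(1R,4R)-1,3,4-trimethylcyclobut-2-ene-1-carbonyl]imidazole | O=C(n1ccnc1)[C@@]1(C)[C@H](C)C(C)=C1 | intermediate
10 | dilithium dienolate of ethyl 2-methyl-3-oxopentanoate | [Li+].[Li+].CCOC(=O)C(C)=C([O-])[CH-]C | intermediate
11 | ethyl 2,4-dimethyl-3,5-dioxo-5-[(1R,4R)-1,3,4-trimethylcyclobut-2-en-1-yl]pentanoate (chain epimers/enols unspecified) | CCOC(=O)C(C)C(=O)C(C)C(=O)[C@@]1(C)[C@H](C)C(C)=C1 | intermediate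
12 | 4-hydroxy-3,5-dimethyl-6-[(1R,4R)-1,3,4-trimethylcyclobut-2-en-1-yl]-2H-pyran-2-one | O=C1OC([C@@]2(C)[C@H](C)C(C)=C2)=C(C)C(O)=C1C | intermediate
13 | 2-methoxy-3,5-dimethyl-6-[(1R,4R)-1,3,4-trimethylcyclobut-2-en-1-yl]-4H-pyran-4-one | COc1oc([C@@]2(C)[C@H](C)C(C)=C2)c(C)c(=O)c1C | intermediate
14 | 2,4-dimethylthiophene | Cc1csc(C)c1 | starting material
15 | 2,4-dimethylthiophene 1,1-dioxide | CC1=CC(C)=CS1(=O)=O | intermediate
16 | bridged sulfone: [4+2] adduct of 13 and 15, a 9-thiatricyclo[4.2.1.0^2,5]non-7-ene 9,9-dioxide with cis ring fusion syn to the pyranone (endo adduct drawn; the sulfone bridgehead configuration is lost on SO2 extrusion) | COc1oc([C@@]2(C)[C@H](C)[C@@]3(C)[C@@H]4S(=O)(=O)[C@@](C)(C=C4C)[C@@H]23)c(C)c(=O)c1C | intermediate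
17 | 2-methoxy-3,5-dimethyl-6-[(1R,6R,7S,8R)-1,3,5,7,8-pentamethylbicyclo[4.2.0]octa-2,4-dien-7-yl]-4H-pyran-4-one (cis-fused; six-membered ring syn to the pyranone) | COc1oc([C@@]2(C)[C@H](C)[C@@]3(C)C=C(C)C=C(C)[C@@H]23)c(C)c(=O)c1C | intermediate
18 | 2-methoxy-3,5-dimethyl-6-[(1S,2R,3S,4R,5R,6R)-1,3,4,5,10-pentamethyl-7,8-dioxatricyclo[4.2.2.0^2,5]dec-9-en-3-yl]-4H-pyran-4-one (peroxide bridge anti to the cyclobutane) | COc1oc([C@@]2(C)[C@H](C)[C@@]3(C)[C@@H]4OO[C@@](C)(C=C4C)[C@@H]23)c(C)c(=O)c1C | target

**Totals**

Total step count: 9. Longest linear sequence: 8 steps (steps 1–7 and 9).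

**Steps most likely to fail**

Step 9. The first cycloaddition may be slower than self-dimerization of 15, or may proceed with poor regio- or π-facial control. Such isomers cannot be removed before the peroxide is formed, because 16 and 17 are not isolated. Fallback: starting from 13, cycloaddition with commercial 4,6-dimethyl-2H-pyran-2-one under high pressure (10–12 kbar, CH2Cl2, 40 °C) should give the bridged lactone F1, a stable compound that can be purified and freed of regio- and face-isomers. Brief thermolysis of F1 (toluene, 110 °C) extrudes CO2 and gives diene 17, which is cooled at once and photooxygenated (TPP, O2, hν, –30 °C) to 18.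

Step 4. Ionization or methyl transfer at the more substituted π-cyclobutenyl may be sluggish, or enantio- and trans-selectivity may be insufficient. Fallback: starting from 5, stereospecific anti-SN2' opening with a methyl cuprate (MeMgBr, CuBr·SMe2 cat., THF, –78 °C) should give the racemic trans acid F2. It is resolved by crystallization of the 1-phenylethylammonium salt F3 (the amine is used as the single enantiomer that gives the less soluble salt of the (1R,4R)-acid); acidification with 1 M HCl returns 6.

Step 5. The neopentyl-type acyl imidazolide may react too slowly with the dienolate, so that proton transfer and O-acylation take over. Fallback: starting from 6, reduction (LiAlH4, Et2O) gives the alcohol F4 and Dess–Martin oxidation gives the aldehyde F5. Aldol addition of dienolate 10 (THF, –78 °C) to F5 gives the δ-hydroxy-β-keto ester F6, and Dess–Martin oxidation of F6 gives 11.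

Further compounds
F1 | step 9 | bridged lactone: [4+2] adduct of 13 and 4,6-dimethyl-2H-pyran-2-one, a 7-oxatricyclo[4.2.2.0^2,5]dec-9-en-8-one with the lactone oxygen on the methyl-bearing bridgehead | COc1oc([C@@]2(C)[C@H](C)[C@@]3(C)[C@@H]4C(=O)O[C@@](C)(C=C4C)[C@@H]23)c(C)c(=O)c1C
F2 | step 4 | racemic trans-1,3,4-trimethylcyclobut-2-ene-1-carboxylic acid (both enantiomers) | OC(=O)[C@@]1(C)[C@H](C)C(C)=C1.OC(=O)[C@]1(C)[C@@H](C)C(C)=C1
F3 | step 4 | 1-phenylethylammonium (1R,4R)-1,3,4-trimethylcyclobut-2-ene-1-carboxylate (amine stereocenter left unspecified in the SMILES) | CC([NH3+])c1ccccc1.[O-]C(=O)[C@@]1(C)[C@H](C)C(C)=C1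
F4 | step 5 | [(1R,4R)-1,3,4-trimethylcyclobut-2-en-1-yl]methanol | OC[C@@]1(C)[C@H](C)C(C)=C1
F5 | step 5 | (1R,4R)-1,3,4-trimethylcyclobut-2-ene-1-carbaldehyde | O=C[C@@]1(C)[C@H](C)C(C)=C1
F6 | step 5 | ethyl 5-hydroxy-2,4-dimethyl-3-oxo-5-[(1R,4R)-1,3,4-trimethylcyclobut-2-en-1-yl]pentanoate (diastereomer mixture) | CCOC(=O)C(C)C(=O)C(C)C(O)[C@@]1(C)[C@H](C)C(C)=C1
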